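**Assumption:** the target, 4,6-dibromo-2-(3,5-dibromo-2-methoxyphenoxy)-3-methoxyphenol, has no stereocentre and is achiral, so no stereocontrol is needed. Commercial availability of 1 and 4 is assumed from memory of supplier catalogues.

## Retrosynthetic overview

1. Target 9 ⇐ phenol 7 by dibromination of the phenol ring; C4 and C6 are each ortho/para to both OH and OMe.
2. Phenol 7 ⇐ diaryl ether aldehyde 5 by Baeyer–Villiger oxidation and formate cleavage (CHO serves as a masked OH).
3. Aldehyde 5 ⇐ phenol 3 + 2-fluoro-3-methoxybenzaldehyde 4 by SNAr, which forms the diaryl ether C–O bond.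
4. Phenol 3 ⇐ commercial 3,5-dibromo-2-methoxybenzaldehyde 1 by Baeyer–Villiger oxidation and formate cleavage, so the ring-A bromines are bought in place.
5. No ring is formed; both benzene rings are purchased. Order of events: ring-A phenol, diaryl ether, ring-B phenol, ring-B bromination.

## Route

Step 1
Reactants: 1 3,5-dibromo-2-methoxybenzaldehyde
Product: 3 3,5-dibromo-2-methoxyphenol, via 3,5-dibromo-2-methoxyphenyl formate 2 (not isolated)
Conditions: mCPBA (1.5 eq), CH2Cl2, rt to 40 °C; then MeOH, cat. HCl, rt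
Reagents that add atoms: mCPBA, OOC(=O)c1cccc(Cl)c1
Why: Baeyer–Villiger (Dakin-type) oxidation, in which the ortho-methoxyaryl group migrates in the Criegee intermediate in preference to hydride to give formate 2, which acid-catalysed methanolysis cleaves to the phenol; no stereocentre is involved.

Step 2
Reactants: 3 3,5-dibromo-2-methoxyphenol; 4 2-fluoro-3-methoxybenzaldehyde
Product: 5 2-(3,5-dibromo-2-methoxyphenoxy)-3-methoxybenzaldehyde
Conditions: K2CO3 (2 eq), DMF, 110 °C, N2
Reagents that add atoms: none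
Why: Nucleophilic aromatic substitution (SNAr), in which the phenoxide displaces the fluoride ortho to the formyl group through a Meisenheimer complex while the unactivated aryl bromides stay untouched.

Step 3
Reactants: 5 2-(3,5-dibromo-2-methoxyphenoxy)-3-methoxybenzaldehyde
Product: 7 2-(3,5-dibromo-2-methoxyphenoxy)-3-methoxyphenol, via 2-(3,5-dibromo-2-methoxyphenoxy)-3-methoxyphenyl formate 6 (not isolated)
Conditions: mCPBA (1.5 eq), CH2Cl2, rt; then MeOH, cat. HCl, rt
Reagents that add atoms: mCPBA, OOC(=O)c1cccc(Cl)c1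
Why: Baeyer–Villiger oxidation of an ortho-aryloxy benzaldehyde, where the electron-rich aryl group migrates to give formate 6 and methanolysis frees the phenol; aryl ethers and aryl bromides are inert to the peracid.

Step 4
Reactants: 7 2-(3,5-dibromo-2-methoxyphenoxy)-3-methoxyphenol
Product: 9 4,6-dibromo-2-(3,5-dibromo-2-methoxyphenoxy)-3-methoxyphenol, via 4-bromo-2-(3,5-dibromo-2-methoxyphenoxy)-3-methoxyphenol 8 (not isolated)
Conditions: Br2 (2.05 eq), AcOH, rt
Reagents that add atoms: bromine, BrBr
Why: Electrophilic aromatic bromination, in which C4 and C6 are each ortho/para to both OH and OMe while C5 and the dibrominated anisole ring are far less activated, so two equivalents of bromine go only to these positions (monobromide 8 and any 6-bromo isomer converge on 9).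

## Compound list

1 | 3,5-dibromo-2-methoxybenzaldehyde | COc1c(Br)cc(Br)cc1C=O | starting material
2 | 3,5-dibromo-2-methoxyphenyl formate | COc1c(Br)cc(Br)cc1OC=O | intermediate (not isolated)
3 | 3,5-dibromo-2-methoxyphenol | COc1c(Br)cc(Br)cc1O | intermediate
4 | 2-fluoro-3-methoxybenzaldehyde | COc1cccc(C=O)c1F | starting material
5 | 2-(3,5-dibromo-2-methoxyphenoxy)-3-methoxybenzaldehyde | COc1cccc(C=O)c1Oc1cc(Br)cc(Br)c1OC | intermediate
6 | 2-(3,5-dibromo-2-methoxyphenoxy)-3-methoxyphenyl formate | COc1cccc(OC=O)c1Oc1cc(Br)cc(Br)c1OC | intermediate (not isolated)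
7 | 2-(3,5-dibromo-2-methoxyphenoxy)-3-methoxyphenol | COc1cccc(O)c1Oc1cc(Br)cc(Br)c1OC | intermediate
8 | 4-bromo-2-(3,5-dibromo-2-methoxyphenoxy)-3-methoxyphenol | COc1c(Br)ccc(O)c1Oc1cc(Br)cc(Br)c1OC | intermediate (not isolated)
9 | 4,6-dibromo-2-(3,5-dibromo-2-methoxyphenoxy)-3-methoxyphenol | COc1c(Br)cc(Br)cc1Oc1c(O)c(Br)cc(Br)c1OC | target

## Summary

Total step count: 4. Longest linear sequence: 4 steps (1 → 3 → 5 → 7 → 9).

## Steps most likely to fail, with fallbacks

**Step 1** (Baeyer–Villiger oxidation of an aldehyde deactivated by two bromines; hydride migration to the benzoic acid may compete). The fallback sets out from compound 4 and comes back to the route at compound 5, so neither phenol 3 nor this oxidation is needed. Compound 4 is heated with excess catechol (Oc1ccccc1O, 3 eq; K2CO3, DMF, 100 °C) in an SNAr reaction to give 2-(2-hydroxyphenoxy)-3-methoxybenzaldehyde F1. Its free phenol then directs bromination (Br2, 2.05 eq, AcOH, rt) ortho and para to itself, while the aldehyde-bearing ring is deactivated, giving 2-(3,5-dibromo-2-hydroxyphenoxy)-3-methoxybenzaldehyde F2. O-Methylation (MeI, K2CO3, DMF, rt) then gives 5.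

**Step 2** (SNAr at a fluoride flanked by OMe, activated by only one ortho-formyl group, with a hindered and weakly nucleophilic dibromophenoxide). The fallback sets out from compound 3 and comes back at compound 7, replacing the formyl activator by a nitro group. Compound 3 reacts with 2-fluoro-1-methoxy-3-nitrobenzene (COc1cccc([N+](=O)[O-])c1F; K2CO3, DMF, 70 °C) to give 1,5-dibromo-2-methoxy-3-(2-methoxy-6-nitrophenoxy)benzene F3. Chemoselective nitro reduction (H2, sulfided Pt/C, EtOAc, rt) gives 2-(3,5-dibromo-2-methoxyphenoxy)-3-methoxyaniline F4. Diazotisation (NaNO2, aq. H2SO4, 0 °C) gives 2-(3,5-dibromo-2-methoxyphenoxy)-3-methoxybenzenediazonium hydrogensulfate F5. Copper-mediated hydroxydediazoniation (Cu2O, large excess Cu(NO3)2, H2O, rt, chosen to outpace Pschorr-type closure to a dibenzofuran) gives 7.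

**Step 3** (Baeyer–Villiger oxidation of aldehyde 5; hydride migration would give the carboxylic acid instead of the formate). The fallback sets out from compound 3 and comes back at compound 7, using a methyl ketone in which only aryl or methyl can migrate. Compound 3 and 1-(2-fluoro-3-methoxyphenyl)ethanone (COc1cccc(C(C)=O)c1F; K2CO3, DMF, 120 °C) give by SNAr 1-[2-(3,5-dibromo-2-methoxyphenoxy)-3-methoxyphenyl]ethanone F6. Baeyer–Villiger oxidation (mCPBA, cat. TFA, CH2Cl2, reflux) gives 2-(3,5-dibromo-2-methoxyphenoxy)-3-methoxyphenyl acetate F7, and methanolysis (MeOH, cat. HCl, rt) gives 7.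

## Further compounds

F1 | step 1 | 2-(2-hydroxyphenoxy)-3-methoxybenzaldehyde | COc1cccc(C=O)c1Oc1ccccc1O
F2 | step 1 | 2-(3,5-dibromo-2-hydroxyphenoxy)-3-methoxybenzaldehyde | COc1cccc(C=O)c1Oc1cc(Br)cc(Br)c1O
F3 | step 2 | 1,5-dibromo-2-methoxy-3-(2-methoxy-6-nitrophenoxy)benzene | COc1cccc([N+](=O)[O-])c1Oc1cc(Br)cc(Br)c1OC
F4 | step 2 | 2-(3,5-dibromo-2-methoxyphenoxy)-3-methoxyaniline | COc1cccc(N)c1Oc1cc(Br)cc(Br)c1OC
F5 | step 2 | 2-(3,5-dibromo-2-methoxyphenoxy)-3-methoxybenzenediazonium hydrogensulfate | COc1cccc([N+]#N)c1Oc1cc(Br)cc(Br)c1OC.OS(=O)(=O)[O-]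
F6 | step 3 | 1-[2-(3,5-dibromo-2-methoxyphenoxy)-3-methoxyphenyl]ethanone | COc1cccc(C(C)=O)c1Oc1cc(Br)cc(Br)c1OC
F7 | step 3 | 2-(3,5-dibromo-2-methoxyphenoxy)-3-methoxyphenyl acetate | COc1cccc(OC(C)=O)c1Oc1cc(Br)cc(Br)c1OC
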